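**Retrosynthetic overview**
1. Aspergilol C ⇐ C17 ketone (hydride from the α face) ⇐ ring B closed last by an intramolecular McMurry coupling of a C2 methyl ketone with the ring A ketone C3; the eight-membered ring enforces the C2=C3 geometry.
2. Ring C ⇐ aldol condensation of the C14 ketone onto a C26/C2 1,2-diketone; Luche reduction, Li/NH3 reductive enol triflation (axial H at C26) and Pd/formate reduction then give the C13=C14 alkene.
3. Ring D stereotriad (C20, C24, C15) ⇐ one-flask Sakurai allylation/titanium-enolate aldol of enone 5 with allylsilane 8 (masked 1,2-diketone) and aldehyde 22.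
4. Aldehyde 22 (ring A; C6, C8, C11) ⇐ (R)-β-citronellene and 2-methylfuran: cyclopentenone, CBS reduction, hydroxyl-directed iridium hydrogenation.
5. Ring order: A and D are made as separate pieces, then C (aldol), then B (McMurry).

Assumption: carbons are labelled C1 to C26 in the order they stand in the target SMILES (oxygen is O18; β is the face of the C16 methyl group), and compounds 1, 6, 9 and 13 are taken as commercial.

**Ring D enone**

Step 1
Reactants: 1 (R)-4-(tert-butyldimethylsilyloxy)cyclopent-2-en-1-one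
Product: 3 (S)-4-isopropylcyclopent-2-en-1-one, via silyloxy ketone 2 (not isolated)
Conditions: i-PrMgCl, CuBr·SMe2 (10 mol %), THF, −78 °C; aq. NH4Cl; then 1,8-diazabicyclo[5.4.0]undec-7-ene (0.2 equiv), CH2Cl2, 0 °C
Reagents that add atoms: isopropylmagnesium chloride, CC(C)[Mg]Cl
Why: Copper-catalysed conjugate addition goes anti to the silyloxy group and E1cB loss of silanol then moves the enone, so the silyloxy stereocentre is traded for the isopropyl-bearing centre (future C20).

Step 2
Reactants: 3 (S)-4-isopropylcyclopent-2-en-1-one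
Product: 4 (S)-2-iodo-4-isopropylcyclopent-2-en-1-one
Conditions: I2, pyridine/CH2Cl2 (1:1), 0 °C to rt
Reagents that add atoms: iodine, II
Why: Johnson α-iodination of an enone (pyridine addition, iodination, elimination) under conditions that leave the γ-stereocentre untouched.

Step 3
Reactants: 4 (S)-2-iodo-4-isopropylcyclopent-2-en-1-one
Product: 5 (S)-4-isopropyl-2-methylcyclopent-2-en-1-one
Conditions: MeZnCl, Pd(PPh3)4 (5 mol %), THF, rt
Reagents that add atoms: methylzinc chloride, C[Zn]Cl
Why: Negishi coupling of the α-iodoenone runs at rt without base, so the enone does not isomerise and C20 is kept.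

**Allylsilane**

Step 4
Reactants: 6 2,3-dimethylbuta-1,3-diene
Product: 8 trimethyl(3-methyl-2-methylenebut-3-en-1-yl)silane, via allylpotassium 7 (not isolated)
Conditions: n-BuLi, KOtBu, hexane, 0 °C; then Me3SiCl, −78 °C to rt
Reagents that add atoms: chlorotrimethylsilane, C[Si](C)(C)Cl
Why: Superbase allylic metalation of the diene followed by silylation gives the isoprenyl-type allylsilane.

**Ring A aldehyde**

Step 5
Reactants: 9 (R)-3,7-dimethylocta-1,6-diene
Product: 11 (R)-4-methylhex-5-en-1-ol, via aldehyde 10 (not isolated)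
Conditions: O3 (1.0 equiv), CH2Cl2/MeOH, −78 °C; then NaBH4, −78 to 0 °C
Reagents that add atoms: ozone, [O-][O+]=O
Why: Ozonolysis picks the electron-rich trisubstituted alkene over the vinyl group and reductive work-up gives the alcohol; C11 comes from the chiral pool.

Step 6
Reactants: 11 (R)-4-methylhex-5-en-1-ol
Product: 12 (R)-6-iodo-3-methylhex-1-ene
Conditions: I2, PPh3, imidazole, CH2Cl2, 0 °C
Reagents that add atoms: iodine, II
Why: Appel iodination of a primary alcohol.

Step 7
Reactants: 13 2-methylfuran; 12 (R)-6-iodo-3-methylhex-1-ene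
Product: 15 2-methyl-5-[(4R)-4-methylhex-5-en-1-yl]furan, via furyllithium 14 (not isolated)
Conditions: n-BuLi, THF, 0 °C; then 12, 0 °C to rt
Reagents that add atoms: none
Why: C5 lithiation of 2-methylfuran and SN2 alkylation by the primary iodide.

Step 8
Reactants: 15 2-methyl-5-[(4R)-4-methylhex-5-en-1-yl]furan
Product: 17 3-methyl-2-[(3R)-3-methylpent-4-en-1-yl]cyclopent-2-en-1-one, via diketone 16 (not isolated)
Conditions: AcOH/H2O, H2SO4 (cat.), 100 °C; then NaOH, EtOH/H2O, reflux
Reagents that add atoms: water, O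
Why: Acid hydrolysis of the furan to the 1,4-diketone and intramolecular aldol condensation (the classical jasmone-type cyclopentenone synthesis) build ring A with C8 and C6 as the enone carbons.

Step 9
Reactants: 17 3-methyl-2-[(3R)-3-methylpent-4-en-1-yl]cyclopent-2-en-1-one
Product: 19 (1S)-2-[(3R)-5-hydroxy-3-methylpentyl]-3-methylcyclopent-2-en-1-ol, via allylic alcohol 18 (not isolated)
Conditions: (R)-1-methyl-3,3-diphenyltetrahydro-1H,3H-pyrrolo[1,2-c][1,3,2]oxazaborole (10 mol %), BH3·SMe2 (2.5 equiv), THF, −20 °C to rt; then NaOH, H2O2, 0 °C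
Reagents that add atoms: hydrogen peroxide, OO
Why: Corey–Bakshi–Shibata reduction (alkenyl arm as the large group) sets the C3 carbinol as S under catalyst control, and the excess borane hydroborates the vinyl group anti-Markovnikov so that oxidation gives the primary alcohol.

Step 10
Reactants: 19 (1S)-2-[(3R)-5-hydroxy-3-methylpentyl]-3-methylcyclopent-2-en-1-ol
Product: 20 (1S,2S,3S)-2-[(3R)-5-hydroxy-3-methylpentyl]-3-methylcyclopentan-1-ol
Conditions: [Ir(cod)(PCy3)(py)]PF6 (10 mol %), H2 (5 atm), CH2Cl2, rt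
Reagents that add atoms: none
Why: Hydroxyl-directed hydrogenation of the tetrasubstituted alkene delivers both hydrogens from the OH face, which sets C6 and C8 with the methyl group and the side chain cis to each other.

Step 11
Reactants: 20 (1S,2S,3S)-2-[(3R)-5-hydroxy-3-methylpentyl]-3-methylcyclopentan-1-ol
Product: 21 (3R)-5-[(1S,2S,5S)-2-hydroxy-5-methylcyclopentyl]-3-methylpentanal
Conditions: 2,2,6,6-tetramethylpiperidin-1-oxyl (10 mol %), PhI(OAc)2, CH2Cl2, rt
Reagents that add atoms: none
Why: Oxoammonium-mediated oxidation is selective for the primary over the secondary alcohol.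

Step 12
Reactants: 21 (3R)-5-[(1S,2S,5S)-2-hydroxy-5-methylcyclopentyl]-3-methylpentanal
Product: 22 (3R)-5-[(1S,2S,5S)-2-(tert-butyldimethylsilyloxy)-5-methylcyclopentyl]-3-methylpentanal
Conditions: t-BuMe2SiCl, imidazole, DMF, rt
Reagents that add atoms: tert-butyldimethylsilyl chloride, CC(C)(C)[Si](C)(C)Cl
Why: Standard silylation of the secondary alcohol; the aldehyde has no α-stereocentre to lose.

**Union and completion**

Step 13
Reactants: 5 (S)-4-isopropyl-2-methylcyclopent-2-en-1-one; 8 trimethyl(3-methyl-2-methylenebut-3-en-1-yl)silane; 22 (3R)-5-[(1S,2S,5S)-2-(tert-butyldimethylsilyloxy)-5-methylcyclopentyl]-3-methylpentanal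
Product: 24 ring D hydroxy ketone (Sakurai–aldol adduct; C14 epimers), via titanium enolate 23 (not isolated)
Conditions: TiCl4, CH2Cl2, −78 °C (5, then 8); then 22, −78 °C; aq. NaHCO3
Reagents that add atoms: none
Why: Hosomi–Sakurai conjugate allylation adds to C24 anti to the C20 isopropyl group and the titanium enolate then undergoes aldol addition anti to the new C24 substituent, which sets the C15 quaternary centre trans (the C14 carbinol is oxidised later).

Step 14
Reactants: 24 ring D hydroxy ketone (Sakurai–aldol adduct; C14 epimers)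
Product: 25 C17 ethylene ketal of 24
Conditions: HOCH2CH2OH, HC(OEt)3, p-toluenesulfonic acid monohydrate (5 mol %), CH2Cl2, rt
Reagents that add atoms: ethane-1,2-diol, OCCO
Why: Acid-catalysed ketalisation of the only ketone masks C17 against enolisation and reduction until the end.

Step 15
Reactants: 25 C17 ethylene ketal of 24
Product: 26 C14 ketone (diene side chain intact)
Conditions: Dess–Martin periodinane, NaHCO3, CH2Cl2, 0 °C to rt
Reagents that add atoms: none
Why: Dess–Martin oxidation of the hindered secondary alcohol removes the C14 stereocentre.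

Step 16
Reactants: 26 C14 ketone (diene side chain intact)
Product: 27 triketone (C14 ketone plus C26/C2 1,2-diketone)
Conditions: O3, CH2Cl2, −78 °C; then PPh3, −78 °C to rt
Reagents that add atoms: ozone, [O-][O+]=O
Why: Ozonolysis of both methylene groups of the 2,3-disubstituted butadiene unmasks the 1,2-diketone; no other alkene is present.

Step 17
Reactants: 27 triketone (C14 ketone plus C26/C2 1,2-diketone)
Product: 29 ring C/D ene-dione (C13=C26), via aldol 28 (not isolated)
Conditions: 1,8-diazabicyclo[5.4.0]undec-7-ene, toluene, rt to 60 °C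
Reagents that add atoms: none
Why: Intramolecular aldol condensation of the C13 enolate onto the activated C26 carbonyl is the only six-membered closure available and dehydration gives the tetrasubstituted ene-dione, closing ring C.

Step 18
Reactants: 29 ring C/D ene-dione (C13=C26)
Product: 30 γ-hydroxy enone (C2 carbinol; epimers)
Conditions: NaBH4, CeCl3·7H2O, MeOH/CH2Cl2, −78 °C
Reagents that add atoms: none
Why: Luche 1,2-reduction takes the unhindered C2 acetyl carbonyl and leaves the C14 carbonyl, which is flanked by the quaternary C15 (the C2 centre is oxidised again later).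

Step 19
Reactants: 30 γ-hydroxy enone (C2 carbinol; epimers)
Product: 32 C14 enol triflate (C13=C14; C26 α-H), via lithium enolate 31 (not isolated)
Conditions: Li, NH3/THF, −78 °C; isoprene; NH3 removed; then PhNTf2, THF, −78 to 0 °C
Reagents that add atoms: N-phenylbis(trifluoromethanesulfonimide), O=S(=O)(N(c1ccccc1)S(=O)(=O)C(F)(F)F)C(F)(F)F
Why: Dissolving-metal enone reduction protonates the β-carbon C26 axially from the α face (Stork's stereoelectronic rule), which places the C2 side chain equatorial and β; the regiodefined C14 enolate is trapped as the triflate, and the C2 alkoxide is too poor a leaving group to eliminate.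

Step 20
Reactants: 32 C14 enol triflate (C13=C14; C26 α-H)
Product: 33 C13=C14 alkene alcohol
Conditions: Pd(OAc)2 (10 mol %), PPh3, HCO2H, Et3N, DMF, 60 °C
Reagents that add atoms: none
Why: Palladium-catalysed formate reduction of an enol triflate gives the trisubstituted C13=C14 alkene without touching C26.

Step 21
Reactants: 33 C13=C14 alkene alcohol
Product: 34 C2,C3-diol
Conditions: Bu4NF, THF, rt to 40 °C
Reagents that add atoms: none
Why: Fluoride cleavage of the only silyl ether.

Step 22
Reactants: 34 C2,C3-diol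
Product: 35 diketone (C2 methyl ketone and C3 ring A ketone)
Conditions: Dess–Martin periodinane, NaHCO3, CH2Cl2, 0 °C to rt
Reagents that add atoms: none
Why: Buffered Dess–Martin oxidation of both secondary alcohols is neutral, so the epimerisable C8 and C26 centres survive; 35 is used at once.

Step 23
Reactants: 35 diketone (C2 methyl ketone and C3 ring A ketone)
Product: 36 aspergilol C skeleton as C17 ethylene ketal
Conditions: TiCl3(DME)1.5, zinc–copper couple, DME, reflux; 35 added over 30 h by syringe pump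
Reagents that add atoms: none
Why: Intramolecular McMurry coupling with zerovalent titanium closes the eight-membered ring B and forms the tetrasubstituted C2=C3 alkene, whose geometry (C26 cis to C8) is enforced by the ring; no stereocentre is formed and the medium is aprotic and base-free.

Step 24
Reactants: 36 aspergilol C skeleton as C17 ethylene ketal
Product: 37 17-dehydroaspergilol C (C17 ketone)
Conditions: pyridinium p-toluenesulfonate (0.3 equiv), acetone/H2O (10:1), 50 °C
Reagents that add atoms: water, O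
Why: Mild acid hydrolysis of the dioxolane; the alkenes are not conjugated to any cation-stabilising group.

Step 25
Reactants: 37 17-dehydroaspergilol C (C17 ketone)
Product: 38 aspergilol C
Conditions: NaBH4, MeOH, 0 °C
Reagents that add atoms: none
Why: Borohydride attacks the trans-hydrindanone from the α face, opposite the C16 angular methyl group (as in 17-keto steroids), to give the 17β (R) alcohol.

**Compound list**
1 | (R)-4-(tert-butyldimethylsilyloxy)cyclopent-2-en-1-one | O=C1C=C[C@H](O[Si](C)(C)C(C)(C)C)C1 | starting material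
2 | (3S,4R)-4-(tert-butyldimethylsilyloxy)-3-isopropylcyclopentan-1-one | O=C1C[C@@H](O[Si](C)(C)C(C)(C)C)[C@H](C(C)C)C1 | intermediate
3 | (S)-4-isopropylcyclopent-2-en-1-one | O=C1C=C[C@H](C(C)C)C1 | intermediate
4 | (S)-2-iodo-4-isopropylcyclopent-2-en-1-one | O=C1C(I)=C[C@H](C(C)C)C1 | intermediate
5 | (S)-4-isopropyl-2-methylcyclopent-2-en-1-one | O=C1C(C)=C[C@H](C(C)C)C1 | intermediate
6 | 2,3-dimethylbuta-1,3-diene | CC(=C)C(C)=C | starting material
7 | (3-methyl-2-methylenebut-3-en-1-yl)potassium | [K]CC(=C)C(C)=C | intermediate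
8 | trimethyl(3-methyl-2-methylenebut-3-en-1-yl)silane | C[Si](C)(C)CC(=C)C(C)=C | intermediate
9 | (R)-3,7-dimethylocta-1,6-diene ((R)-β-citronellene) | C=C[C@H](C)CCC=C(C)C | starting material
10 | (R)-4-methylhex-5-enal | C=C[C@H](C)CCC=O | intermediate
11 | (R)-4-methylhex-5-en-1-ol | C=C[C@H](C)CCCO | intermediate
12 | (R)-6-iodo-3-methylhex-1-ene | C=C[C@H](C)CCCI | intermediate
13 | 2-methylfuran | Cc1ccco1 | starting material
14 | (5-methylfuran-2-yl)lithium | [Li]c1ccc(C)o1 | intermediate
15 | 2-methyl-5-[(4R)-4-methylhex-5-en-1-yl]furan | Cc1ccc(CCC[C@@H](C)C=C)o1 | intermediate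
16 | (9R)-9-methylundec-10-ene-2,5-dione | CC(=O)CCC(=O)CCC[C@@H](C)C=C | intermediate
17 | 3-methyl-2-[(3R)-3-methylpent-4-en-1-yl]cyclopent-2-en-1-one | CC1=C(CC[C@@H](C)C=C)C(=O)CC1 | intermediate
18 | (1S)-3-methyl-2-[(3R)-3-methylpent-4-en-1-yl]cyclopent-2-en-1-ol | O[C@H]1CCC(C)=C1CC[C@@H](C)C=C | intermediate
19 | (1S)-2-[(3R)-5-hydroxy-3-methylpentyl]-3-methylcyclopent-2-en-1-ol | O[C@H]1CCC(C)=C1CC[C@@H](C)CCO | intermediate
20 | (1S,2S,3S)-2-[(3R)-5-hydroxy-3-methylpentyl]-3-methylcyclopentan-1-ol | O[C@H]1CC[C@H](C)[C@@H]1CC[C@@H](C)CCO | intermediate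
21 | (3R)-5-[(1S,2S,5S)-2-hydroxy-5-methylcyclopentyl]-3-methylpentanal | O[C@H]1CC[C@H](C)[C@@H]1CC[C@@H](C)CC=O | intermediate
22 | (3R)-5-[(1S,2S,5S)-2-(tert-butyldimethylsilyloxy)-5-methylcyclopentyl]-3-methylpentanal | CC(C)(C)[Si](C)(C)O[C@H]1CC[C@H](C)[C@@H]1CC[C@@H](C)CC=O | intermediate
23 | trichlorotitanium enolate of the C24-allylated ring D ketone | CC1=C(O[Ti](Cl)(Cl)Cl)C[C@@H](C(C)C)[C@@H]1CC(=C)C(C)=C | intermediate
24 | ring D hydroxy ketone (C17 ketone; C15 β-methyl and α-C14H(OH) chain to ring A; C24 β-CH2C(=CH2)C(CH3)=CH2; C20 α-isopropyl; C14 epimers) | O=C1C[C@@H](C(C)C)[C@H](CC(=C)C(C)=C)[C@@]1(C)C(O)C[C@H](C)CC[C@H]1[C@@H](C)CC[C@@H]1O[Si](C)(C)C(C)(C)C | intermediate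
25 | C17 ethylene ketal of 24 | O1CCOC12C[C@@H](C(C)C)[C@H](CC(=C)C(C)=C)[C@@]2(C)C(O)C[C@H](C)CC[C@H]1[C@@H](C)CC[C@@H]1O[Si](C)(C)C(C)(C)C | intermediate
26 | C14 ketone (C17 ethylene ketal; diene side chain intact) | O1CCOC12C[C@@H](C(C)C)[C@H](CC(=C)C(C)=C)[C@@]2(C)C(=O)C[C@H](C)CC[C@H]1[C@@H](C)CC[C@@H]1O[Si](C)(C)C(C)(C)C | intermediate
27 | triketone (C14 ketone plus C26/C2 1,2-diketone; C17 ethylene ketal) | O1CCOC12C[C@@H](C(C)C)[C@H](CC(=O)C(C)=O)[C@@]2(C)C(=O)C[C@H](C)CC[C@H]1[C@@H](C)CC[C@@H]1O[Si](C)(C)C(C)(C)C | intermediate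
28 | C26 tertiary aldol (ring C closed; C13 and C26 unassigned) | O1CCOC12C[C@@H](C(C)C)[C@@H]3CC(O)(C(C)=O)C(C(=O)[C@@]23C)[C@H](C)CC[C@H]1[C@@H](C)CC[C@@H]1O[Si](C)(C)C(C)(C)C | intermediate
29 | ring C/D ene-dione (C13=C26; C14 ketone; C2 acetyl; C17 ethylene ketal) | O1CCOC12C[C@@H](C(C)C)[C@@H]3CC(C(C)=O)=C(C(=O)[C@@]23C)[C@H](C)CC[C@H]1[C@@H](C)CC[C@@H]1O[Si](C)(C)C(C)(C)C | intermediate
30 | γ-hydroxy enone (C2 carbinol, epimers; C14 ketone; C13=C26) | O1CCOC12C[C@@H](C(C)C)[C@@H]3CC(C(C)O)=C(C(=O)[C@@]23C)[C@H](C)CC[C@H]1[C@@H](C)CC[C@@H]1O[Si](C)(C)C(C)(C)C | intermediate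
31 | dilithium C14 enolate/C2 alkoxide (C26 α-H) | O1CCOC12C[C@@H](C(C)C)[C@@H]3C[C@H](C(C)O[Li])C(=C(O[Li])[C@@]23C)[C@H](C)CC[C@H]1[C@@H](C)CC[C@@H]1O[Si](C)(C)C(C)(C)C | intermediate
32 | C14 enol triflate (C13=C14; C26 α-H; C2 carbinol) | O1CCOC12C[C@@H](C(C)C)[C@@H]3C[C@H](C(C)O)C(=C(OS(=O)(=O)C(F)(F)F)[C@@]23C)[C@H](C)CC[C@H]1[C@@H](C)CC[C@@H]1O[Si](C)(C)C(C)(C)C | intermediate
33 | C13=C14 alkene alcohol (C2 carbinol; C3 silyl ether) | O1CCOC12C[C@@H](C(C)C)[C@@H]3C[C@H](C(C)O)C(=C[C@@]23C)[C@H](C)CC[C@H]1[C@@H](C)CC[C@@H]1O[Si](C)(C)C(C)(C)C | intermediate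
34 | C2,C3-diol | O1CCOC12C[C@@H](C(C)C)[C@@H]3C[C@H](C(C)O)C(=C[C@@]23C)[C@H](C)CC[C@H]1[C@@H](C)CC[C@@H]1O | intermediate
35 | diketone (C2 methyl ketone and C3 ring A ketone; C17 ethylene ketal) | O1CCOC12C[C@@H](C(C)C)[C@@H]3C[C@H](C(C)=O)C(=C[C@@]23C)[C@H](C)CC[C@H]1[C@@H](C)CCC1=O | intermediate
36 | aspergilol C skeleton as C17 ethylene ketal | C/C1=C2\CC[C@H](C)[C@@H]2CC[C@@H](C)C2=C[C@@]3(C)C4(OCCO4)C[C@@H](C(C)C)[C@@H]3C[C@@H]21 | intermediate
37 | 17-dehydroaspergilol C (C17 ketone) | C/C1=C2\CC[C@H](C)[C@@H]2CC[C@@H](C)C2=C[C@@]3(C)C(=O)C[C@@H](C(C)C)[C@@H]3C[C@@H]21 | intermediate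
38 | aspergilol C | C/C1=C2\CC[C@H](C)[C@@H]2CC[C@@H](C)C2=C[C@@]3(C)[C@H](O)C[C@@H](C(C)C)[C@@H]3C[C@@H]21 | target

**Totals**
Total step count: 25. Longest linear sequence: 21 steps (steps 5 to 12, then 13 to 25, from 9).

**Three steps most likely to fail**

Step 23 (McMurry closure of ring B). The risks are epimerisation at C8 (a cis-2,3-disubstituted cyclopentanone) or at C26 before coupling, and oligomerisation. The fallback sets out from 35 and comes back at 36. KN(SiMe3)2 and N-(5-chloro-2-pyridyl)bis(trifluoromethanesulfonimide) in THF at −78 °C enolise 35 kinetically toward C4 and the C1 methyl group and give the bis(enol triflate) F1. Pd(PPh3)4, Me3SnSnMe3 and LiCl in dioxane at 100 °C under high dilution then close ring B by an intramolecular Stille–Kelly coupling to the cyclic 1,3-diene F2 (C4=C3–C2=C1H2). Hydrogen with (naphthalene)Cr(CO)3 as catalyst adds 1,4 across the s-cis diene and gives the C2=C3 alkene of 36 with the C1 methyl cis to C4.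

Step 19 (reductive enol triflation in the presence of the free C2 alkoxide). The risks are triflation or loss of the C2 oxygen and incomplete trapping. The fallback sets out from 30 and comes back at 34. t-BuMe2SiOTf and 2,6-lutidine give the bis(silyl ether) F3. Hydrogen over Pd/C adds from the α face, away from the C16 methyl group, and gives the saturated ketone F4 with the C26 hydrogen α. KN(SiMe3)2 then PhNTf2 give the enol triflate F5, since C13 carries the only α-hydrogen. Pd(OAc)2, PPh3, HCO2H and Et3N give the alkene F6, and Bu4NF removes both silyl groups to give 34.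

Step 13 (one-flask Sakurai allylation and aldol addition). The risks are a sluggish aldol of the hindered titanium enolate at the quaternary centre and acid damage to the diene. The fallback sets out from 5 and 8 and comes back at 24. Conjugate allylation catalysed by Me3SiNTf2 (5 mol %) in CH2Cl2 at −78 °C gives the isolable silyl enol ether F7 with the same anti selectivity. A Mukaiyama aldol addition of F7 to 22 with BF3·OEt2 at −78 °C then gives 24.

**Further compounds**
F1 | step 23 | bis(enol triflate) of 35 (C3 triflate with C3=C4; C2 triflate with C2=C1H2) | O1CCOC12C[C@@H](C(C)C)[C@@H]3C[C@H](C(=C)OS(=O)(=O)C(F)(F)F)C(=C[C@@]23C)[C@H](C)CC[C@H]1[C@@H](C)CC=C1OS(=O)(=O)C(F)(F)F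
F2 | step 23 | tetracyclic 1,3-diene (ring B closed; C4=C3–C2=C1H2; C17 ethylene ketal) | C=C1C2=CC[C@H](C)[C@@H]2CC[C@@H](C)C2=C[C@@]3(C)C4(OCCO4)C[C@@H](C(C)C)[C@@H]3C[C@@H]21
F3 | step 19 | C2,C3-bis(tert-butyldimethylsilyl) ether of 30 | O1CCOC12C[C@@H](C(C)C)[C@@H]3CC(C(C)O[Si](C)(C)C(C)(C)C)=C(C(=O)[C@@]23C)[C@H](C)CC[C@H]1[C@@H](C)CC[C@@H]1O[Si](C)(C)C(C)(C)C
F4 | step 19 | saturated C14 ketone (C26 α-H; C13 unassigned) | O1CCOC12C[C@@H](C(C)C)[C@@H]3C[C@H](C(C)O[Si](C)(C)C(C)(C)C)C(C(=O)[C@@]23C)[C@H](C)CC[C@H]1[C@@H](C)CC[C@@H]1O[Si](C)(C)C(C)(C)C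
F5 | step 19 | C14 enol triflate, bis(silyl ether) | O1CCOC12C[C@@H](C(C)C)[C@@H]3C[C@H](C(C)O[Si](C)(C)C(C)(C)C)C(=C(OS(=O)(=O)C(F)(F)F)[C@@]23C)[C@H](C)CC[C@H]1[C@@H](C)CC[C@@H]1O[Si](C)(C)C(C)(C)C
F6 | step 19 | C13=C14 alkene, bis(silyl ether) | O1CCOC12C[C@@H](C(C)C)[C@@H]3C[C@H](C(C)O[Si](C)(C)C(C)(C)C)C(=C[C@@]23C)[C@H](C)CC[C@H]1[C@@H](C)CC[C@@H]1O[Si](C)(C)C(C)(C)C
F7 | step 13 | trimethylsilyl enol ether of the C24-allylated ring D ketone | C[Si](C)(C)OC1=C(C)[C@@H](CC(=C)C(C)=C)[C@H](C(C)C)C1
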